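**Plan**

1. Retrosynthesis: the acid comes from an allyl ester. C13=C14 is cut (Horner–Wadsworth–Emmons) to an 8-hydroxy-13-ketone, which is folded back into a cyclic enol ether (oxygen bridging C8 and C13, a ring absent from the target). The C9–C10 and C8–O bonds are then cut together, leaving a ring-A cyclohexene that carries the whole C6–C16 chain.
2. Ring A is cut at C3–C4 and C5=C10 (Michael addition and aldol condensation, Robinson annulation) to ethyl vinyl ketone and an acyclic β-keto ester, itself made from 6-methylhept-5-en-2-one and methyl 2-methyl-3-oxobutanoate.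
3. Forward order: chain, then ring A (step 5), removal of the C1 carbonyl helper with alkene transposition (steps 6 and 7), then ring B together with the temporary pyran ring (step 10), pyran opening, enoate, acid.
4. Stereochemistry: C4 by catalytic asymmetric Michael addition; C5 by a reagent-controlled C1 carbinol relayed through an anti 1,3-reductive transposition; C10, C9 and C8 in the ring-B closure (C5 control, E geometry of C8=C9, internal oxygen delivery); C13=C14 E from the olefination.
5. Enabling feature: in the precursor the trisubstituted C1=C10 alkene of ring A (tertiary cation at C10) lies five atoms from C9 of the E-C8=C9 alkene through C5–C6–C7, and the C13 carbonyl oxygen lies six atoms from C8. One protonation therefore closes ring B and ties C8 to oxygen in a ring that is opened afterwards.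

Key step: step 10

Remark: labdane numbering (C1–C20) is used for all intermediates; the facial sense of the cinchona-catalysed Michael addition in step 5 is assigned by analogy with related β-keto esters, and the pseudoenantiomeric quinine-derived catalyst would be taken if the opposite sense were found.

**Route**

Step 1
Reactants: 1 6-methylhept-5-en-2-one
Product: 2 2-methyl-2-(4-methylpent-3-en-1-yl)-1,3-dioxolane
Conditions: ethylene glycol, PPTS (cat.), benzene, reflux, Dean–Stark
Reagents that add atoms: ethylene glycol, OCCO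
Why: Acid-catalysed ketalization with azeotropic removal of water masks the ketone as a dioxolane that should survive the base, hydride and Mitsunobu steps ahead.

Step 2
Reactants: 2 2-methyl-2-(4-methylpent-3-en-1-yl)-1,3-dioxolane
Product: 3 (E)-2-methyl-5-(2-methyl-1,3-dioxolan-2-yl)pent-2-en-1-ol
Conditions: SeO2 (10 mol %), t-BuOOH, CH2Cl2, rt
Reagents that add atoms: selenium dioxide (oxygen carrier), O=[Se]=O; tert-butyl hydroperoxide (terminal oxidant), CC(C)(C)OO
Why: Riley-type allylic oxidation (ene reaction, then 2,3-sigmatropic shift) attacks the methyl group trans to the chain of the prenyl unit, which fixes the E geometry of the future C8=C9 alkene.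

Step 3
Reactants: 3 (E)-2-methyl-5-(2-methyl-1,3-dioxolan-2-yl)pent-2-en-1-ol
Product: 4 2-[(E)-5-bromo-4-methylpent-3-en-1-yl]-2-methyl-1,3-dioxolane
Conditions: CBr4, PPh3, CH2Cl2, 0 °C
Reagents that add atoms: carbon tetrabromide, BrC(Br)(Br)Br
Why: The Appel reaction converts the primary allylic alcohol into the bromide under neutral conditions, without allylic shift and without loss of the ketal.

Step 4
Reactants: 4 2-[(E)-5-bromo-4-methylpent-3-en-1-yl]-2-methyl-1,3-dioxolane; 5 methyl 2-methyl-3-oxobutanoate
Product: 6 methyl (E)-2,6-dimethyl-9-(2-methyl-1,3-dioxolan-2-yl)-3-oxonon-6-enoate (both C2 epimers)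
Conditions: 5, NaH, THF, 0 °C; n-BuLi, 0 °C; then 4, 0 °C to rt; aq. NH4Cl
Reagents that add atoms: none
Why: γ-Alkylation of the β-keto ester dianion takes place at the more basic terminal carbon by SN2 displacement of the primary allylic bromide, joining C6 to C7 and leaving the α-methyl β-keto ester ready for the Michael step.

Step 5
Reactants: 6 methyl (E)-2,6-dimethyl-9-(2-methyl-1,3-dioxolan-2-yl)-3-oxonon-6-enoate; 7 pent-1-en-3-one (ethyl vinyl ketone)
Product: 9 methyl (1R)-1,3-dimethyl-2-[(E)-3-methyl-6-(2-methyl-1,3-dioxolan-2-yl)hex-3-en-1-yl]-4-oxocyclohex-2-ene-1-carboxylate, via diketone 8 (not isolated)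
Conditions: 9-O-(9-phenanthryl)cupreidine (quinidine-derived 6′-hydroxy catalyst, 10 mol %), toluene, rt; then pyrrolidine, AcOH, 80 °C
Reagents that add atoms: none
Why: Bifunctional cinchona-catalysed Michael addition of the α-methyl β-keto ester to the enone should set the quaternary C4 centre (R) by face-selective attack of the hydrogen-bonded enol, and enamine-mediated aldol condensation of the ethyl ketone carbon (C10) onto the C5 ketone then closes ring A (Robinson annulation), the enamine forming only at the unhindered ketone.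

Step 6
Reactants: 9 methyl (1R)-1,3-dimethyl-2-[(E)-3-methyl-6-(2-methyl-1,3-dioxolan-2-yl)hex-3-en-1-yl]-4-oxocyclohex-2-ene-1-carboxylate
Product: 10 methyl (1R,4R)-4-hydroxy-1,3-dimethyl-2-[(E)-3-methyl-6-(2-methyl-1,3-dioxolan-2-yl)hex-3-en-1-yl]cyclohex-2-ene-1-carboxylate
Conditions: (S)-2-methyl-CBS-oxazaborolidine (20 mol %), catecholborane, toluene, −78 °C
Reagents that add atoms: none
Why: Corey–Bakshi–Shibata reduction delivers hydride under catalyst control to one face of the α-methyl enone (alkenyl side as the large group), which should set the (R)-C1 carbinol cis to the C4 methyl group without touching ester, ketal or the isolated alkene.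

Step 7
Reactants: 10 methyl (1R,4R)-4-hydroxy-1,3-dimethyl-2-[(E)-3-methyl-6-(2-methyl-1,3-dioxolan-2-yl)hex-3-en-1-yl]cyclohex-2-ene-1-carboxylate
Product: 13 methyl (1R,2R)-1,3-dimethyl-2-[(E)-3-methyl-6-(2-methyl-1,3-dioxolan-2-yl)hex-3-en-1-yl]cyclohex-3-ene-1-carboxylate, via sulfonylhydrazide 11 (not isolated), via allylic diazene 12 (not isolated)
Conditions: 2-nitrobenzenesulfonylhydrazide, PPh3, diethyl azodicarboxylate, N-methylmorpholine, −30 °C to 23 °C
Reagents that add atoms: none
Why: Mitsunobu displacement with inversion gives the C1 sulfonylhydrazide, which loses sulfinic acid to the allylic diazene, and retro-ene loss of N2 delivers hydrogen suprafacially to C5 on the face of the C4 ester while moving the alkene to C1=C10 (reductive 1,3-transposition), so that the C1 centre is relayed to C5 and the C1 oxygen helper is removed.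

Step 8
Reactants: 13 methyl (1R,2R)-1,3-dimethyl-2-[(E)-3-methyl-6-(2-methyl-1,3-dioxolan-2-yl)hex-3-en-1-yl]cyclohex-3-ene-1-carboxylate
Product: 15 (E)-8-[(1R,6R)-6-(hydroxymethyl)-2,6-dimethylcyclohex-2-en-1-yl]-6-methyloct-5-en-2-one, via dioxolane alcohol 14 (not isolated)
Conditions: LiAlH4, THF, 0 °C to rt; then 1 M HCl, rt
Reagents that add atoms: water (ketone oxygen), O
Why: LiAlH4 reduces the neopentyl methyl ester to the primary C18 alcohol while the ketal masks the ketone, and the acidic work-up then hydrolyses the dioxolane.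

Step 9
Reactants: 15 (E)-8-[(1R,6R)-6-(hydroxymethyl)-2,6-dimethylcyclohex-2-en-1-yl]-6-methyloct-5-en-2-one
Product: 16 [(1R,2R)-1,3-dimethyl-2-[(E)-3-methyl-7-oxooct-3-en-1-yl]cyclohex-3-en-1-yl]methyl acetate
Conditions: Ac2O, pyridine, DMAP (cat.), CH2Cl2, rt
Reagents that add atoms: acetic anhydride, CC(=O)OC(C)=O
Why: DMAP-catalysed acylation of the only hydroxyl group installs the C18 acetate of the target before the acid-mediated steps.

Step 10
Reactants: 16 [(1R,2R)-1,3-dimethyl-2-[(E)-3-methyl-7-oxooct-3-en-1-yl]cyclohex-3-en-1-yl]methyl acetate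
Product: 18 [(4aR,6aR,7R,10aS,10bR)-3,4a,7,10a-tetramethyl-4a,5,6,6a,7,8,9,10,10a,10b-decahydro-1H-benzo[f]chromen-7-yl]methyl acetate (8α,13-epoxy-14,15-dinorlabd-12-en-18-yl acetate), via oxocarbenium fluorosulfate 17 (not isolated)
Conditions: FSO3H, 2-nitropropane, −78 °C; then Et3N
Reagents that add atoms: none
Why: Protonation of the C1=C10 ring alkene at C1 gives the tertiary C10 cation, which is attacked by C9 of the E-configured C8=C9 alkene through a chair-like transition state, and the resulting tertiary C8 cation is captured by the C13 carbonyl oxygen to give oxocarbenium ion 17, which loses H-12 on quenching. The closest known reaction type is the superacid-mediated, carbonyl-terminated cation–olefin cyclization of monocyclic and acyclic terpenoid ketones to bicyclic and tricyclic enol ethers. Ring B closes by C9–C10 bond formation in a 6-endo-trig mode with respect to the C8=C9 alkene, and the temporary pyran ring closes by six-membered attack of the carbonyl oxygen on C8. C10 is set by the existing C5 centre, whose equatorial C6 tether forces equatorial bond formation at C10 and hence the trans ring fusion with an axial methyl group; C9 and C8 follow from the E geometry of the alkene and antiperiplanar addition across it, the internal oxygen arriving equatorially to give the 8α C–O bond. The step needs initiation at the ring alkene and retention of the C5 configuration: protonation of the chain alkene is reversible and opens no comparably favourable chair closure, and at −78 °C ring closure from the C10 cation should outrun proton loss or hydride shift.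

Step 11
Reactants: 18 [(4aR,6aR,7R,10aS,10bR)-3,4a,7,10a-tetramethyl-4a,5,6,6a,7,8,9,10,10a,10b-decahydro-1H-benzo[f]chromen-7-yl]methyl acetate
Product: 19 [(1R,4aS,5R,6R,8aR)-6-hydroxy-1,4a,6-trimethyl-5-(3-oxobutyl)decahydronaphthalen-1-yl]methyl acetate
Conditions: 0.2 M HCl, THF–H2O, rt
Reagents that add atoms: water, O
Why: Acid-catalysed hydration of the cyclic enol ether (protonation at C12, addition of water at C13, opening of the hemiketal) cleaves the temporary ring to the tertiary 8α-alcohol and the C13 methyl ketone under conditions too mild for acetate hydrolysis or dehydration of the tertiary alcohol.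

Step 12
Reactants: 19 [(1R,4aS,5R,6R,8aR)-6-hydroxy-1,4a,6-trimethyl-5-(3-oxobutyl)decahydronaphthalen-1-yl]methyl acetate; 20 allyl (diethoxyphosphoryl)acetate
Product: 21 allyl (E)-5-[(1R,2R,4aR,5R,8aS)-5-(acetoxymethyl)-2-hydroxy-2,5,8a-trimethyldecahydronaphthalen-1-yl]-3-methylpent-2-enoate
Conditions: 20, NaH, THF, 0 °C; then 19, rt to 50 °C
Reagents that add atoms: none
Why: Horner–Wadsworth–Emmons olefination of the methyl ketone with the stabilized phosphonate anion should give mainly the E trisubstituted enoate (ester anti to the larger C12 chain), the minor Z isomer being removed by chromatography, and the weakly basic anion should leave the acetate and the free tertiary alcohol alone.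

Step 13
Reactants: 21 allyl (E)-5-[(1R,2R,4aR,5R,8aS)-5-(acetoxymethyl)-2-hydroxy-2,5,8a-trimethyldecahydronaphthalen-1-yl]-3-methylpent-2-enoate
Product: 22 (E)-5-[(1R,2R,4aR,5R,8aS)-5-(acetoxymethyl)-2-hydroxy-2,5,8a-trimethyldecahydronaphthalen-1-yl]-3-methylpent-2-enoic acid (18-acetoxy-8α-hydroxylabd-13E-en-15-oic acid)
Conditions: Pd(PPh3)4 (5 mol %), morpholine, THF, rt; dilute acid work-up
Reagents that add atoms: none
Why: Tsuji–Trost deallylation, in which zerovalent palladium ionizes the allyl ester to a π-allyl complex that morpholine traps, frees the acid without touching the acetate, the tertiary alcohol or the enoate geometry.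

**Compound list**

1 | 6-methylhept-5-en-2-one | CC(C)=CCCC(C)=O | starting material
2 | 2-methyl-2-(4-methylpent-3-en-1-yl)-1,3-dioxolane | CC(C)=CCCC1(C)OCCO1 | intermediate
3 | (E)-2-methyl-5-(2-methyl-1,3-dioxolan-2-yl)pent-2-en-1-ol | OC/C(C)=C/CCC1(C)OCCO1 | intermediate
4 | 2-[(E)-5-bromo-4-methylpent-3-en-1-yl]-2-methyl-1,3-dioxolane | BrC/C(C)=C/CCC1(C)OCCO1 | intermediate
5 | methyl 2-methyl-3-oxobutanoate | COC(=O)C(C)C(C)=O | starting material
6 | methyl (E)-2,6-dimethyl-9-(2-methyl-1,3-dioxolan-2-yl)-3-oxonon-6-enoate | COC(=O)C(C)C(=O)CC/C(C)=C/CCC1(C)OCCO1 | intermediate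
7 | pent-1-en-3-one | C=CC(=O)CC | starting material
8 | methyl (2R,6E)-2,6-dimethyl-9-(2-methyl-1,3-dioxolan-2-yl)-3-oxo-2-(3-oxopentyl)non-6-enoate | COC(=O)[C@](C)(CCC(=O)CC)C(=O)CC/C(C)=C/CCC1(C)OCCO1 | intermediate
9 | methyl (1R)-1,3-dimethyl-2-[(E)-3-methyl-6-(2-methyl-1,3-dioxolan-2-yl)hex-3-en-1-yl]-4-oxocyclohex-2-ene-1-carboxylate | COC(=O)[C@]1(C)CCC(=O)C(C)=C1CC/C(C)=C/CCC2(C)OCCO2 | intermediate
10 | methyl (1R,4R)-4-hydroxy-1,3-dimethyl-2-[(E)-3-methyl-6-(2-methyl-1,3-dioxolan-2-yl)hex-3-en-1-yl]cyclohex-2-ene-1-carboxylate | COC(=O)[C@]1(C)CC[C@@H](O)C(C)=C1CC/C(C)=C/CCC2(C)OCCO2 | intermediate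
11 | methyl (1R,4S)-1,3-dimethyl-2-[(E)-3-methyl-6-(2-methyl-1,3-dioxolan-2-yl)hex-3-en-1-yl]-4-[1-(2-nitrophenylsulfonyl)hydrazin-1-yl]cyclohex-2-ene-1-carboxylate | COC(=O)[C@]1(C)CC[C@H](N(N)S(=O)(=O)c2ccccc2[N+](=O)[O-])C(C)=C1CC/C(C)=C/CCC2(C)OCCO2 | intermediate
12 | methyl (1R,4S)-4-diazenyl-1,3-dimethyl-2-[(E)-3-methyl-6-(2-methyl-1,3-dioxolan-2-yl)hex-3-en-1-yl]cyclohex-2-ene-1-carboxylate | COC(=O)[C@]1(C)CC[C@H](N=N)C(C)=C1CC/C(C)=C/CCC2(C)OCCO2 | intermediate
13 | methyl (1R,2R)-1,3-dimethyl-2-[(E)-3-methyl-6-(2-methyl-1,3-dioxolan-2-yl)hex-3-en-1-yl]cyclohex-3-ene-1-carboxylate | COC(=O)[C@]1(C)CCC=C(C)[C@H]1CC/C(C)=C/CCC2(C)OCCO2 | intermediate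
14 | [(1R,2R)-1,3-dimethyl-2-[(E)-3-methyl-6-(2-methyl-1,3-dioxolan-2-yl)hex-3-en-1-yl]cyclohex-3-en-1-yl]methanol | OC[C@]1(C)CCC=C(C)[C@H]1CC/C(C)=C/CCC2(C)OCCO2 | intermediate
15 | (E)-8-[(1R,6R)-6-(hydroxymethyl)-2,6-dimethylcyclohex-2-en-1-yl]-6-methyloct-5-en-2-one | OC[C@]1(C)CCC=C(C)[C@H]1CC/C(C)=C/CCC(C)=O | intermediate
16 | [(1R,2R)-1,3-dimethyl-2-[(E)-3-methyl-7-oxooct-3-en-1-yl]cyclohex-3-en-1-yl]methyl acetate | CC(=O)OC[C@]1(C)CCC=C(C)[C@H]1CC/C(C)=C/CCC(C)=O | intermediate
17 | tricyclic 8,13-epoxy oxocarbenium fluorosulfate (O-alkylated C13 ketone, oxygen bonded to C8) | CC(=O)OC[C@]1(C)CCC[C@]2(C)[C@@H](CCC(C)=[O+]3)[C@@]3(C)CC[C@@H]12.[O-]S(=O)(=O)F | intermediate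
18 | [(4aR,6aR,7R,10aS,10bR)-3,4a,7,10a-tetramethyl-4a,5,6,6a,7,8,9,10,10a,10b-decahydro-1H-benzo[f]chromen-7-yl]methyl acetate | CC(=O)OC[C@]1(C)CCC[C@]2(C)[C@@H](CC=C(C)O3)[C@@]3(C)CC[C@@H]12 | intermediate
19 | [(1R,4aS,5R,6R,8aR)-6-hydroxy-1,4a,6-trimethyl-5-(3-oxobutyl)decahydronaphthalen-1-yl]methyl acetate | CC(=O)OC[C@]1(C)CCC[C@]2(C)[C@@H](CCC(C)=O)[C@](C)(O)CC[C@@H]12 | intermediate
20 | allyl (diethoxyphosphoryl)acetate | C=CCOC(=O)CP(=O)(OCC)OCC | starting material
21 | allyl (E)-5-[(1R,2R,4aR,5R,8aS)-5-(acetoxymethyl)-2-hydroxy-2,5,8a-trimethyldecahydronaphthalen-1-yl]-3-methylpent-2-enoate | CC(=O)OC[C@]1(C)CCC[C@]2(C)[C@@H](CC/C(C)=C/C(=O)OCC=C)[C@](C)(O)CC[C@@H]12 | intermediate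
22 | (E)-5-[(1R,2R,4aR,5R,8aS)-5-(acetoxymethyl)-2-hydroxy-2,5,8a-trimethyldecahydronaphthalen-1-yl]-3-methylpent-2-enoic acid | CC(=O)OC[C@]1(C)CCC[C@]2(C)[C@@H](CC/C(C)=C/C(=O)O)[C@](C)(O)CC[C@@H]12 | target

**Count**

Total steps: 13. Longest linear sequence: 13 steps (1 to 22).

**Steps most likely to fail**

Step 10. The chain alkene may be protonated before the ring alkene, so that the C8 cation is captured by the ketone oxygen as a monocyclic pyran that does not go on to ring B, or the acid-labile enol ether may not survive isolation. The fallback changes the termination from internal oxygen capture to external hydration and sets out from 16. Olefination of 16 with 20 (NaH, THF) would give allyl (2E,6E)-9-[(1R,6R)-6-(acetoxymethyl)-2,6-dimethylcyclohex-2-en-1-yl]-3,7-dimethylnona-2,6-dienoate F1, in which no ketone is left and the conjugated C13=C14 alkene is too electron-poor to take part. Protonative cyclization of F1 (FSO3H, 2-nitropropane, −78 °C) followed by a cold aqueous quench should hydrate the C8 cation from the equatorial side and come back to the route at 21.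

Step 5. Facial selectivity in the Michael addition may be low because the acyclic β-keto ester can react through two enol geometries, which would erode the C4 configuration on which every later centre depends. The fallback replaces catalyst control by a covalently bound auxiliary and sets out from 6. Condensation of 6 with (R)-1-phenylethylamine (molecular sieves, toluene) would give methyl (2Z,6E)-2,6-dimethyl-9-(2-methyl-1,3-dioxolan-2-yl)-3-[[(1R)-1-phenylethyl]amino]nona-2,6-dienoate F2, whose geometry is locked by the internal hydrogen bond. Addition of F2 to 7 (THF, rt) should give the imine methyl (2R,6E)-2,6-dimethyl-9-(2-methyl-1,3-dioxolan-2-yl)-2-(3-oxopentyl)-3-[[(1R)-1-phenylethyl]imino]non-6-enoate F3, and buffered aqueous acetic acid would hydrolyse F3 and come back to the route at 8, which is then closed to 9 with pyrrolidine and AcOH as in step 5. The enantiomer of the amine would be exchanged if the sense of induction required it.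

Step 7. The Mitsunobu displacement at the hindered allylic C1 carbinol may be outrun by elimination to a cyclohexadiene or may proceed with allylic shift, so that hydrogen is not delivered cleanly to C5. The fallback uses a π-allyl palladium hydride transfer instead of the diazene and sets out from 10. Formylation of 10 (formic acid, N,N′-dicyclohexylcarbodiimide, DMAP, CH2Cl2) would give methyl (1R,4R)-4-(formyloxy)-1,3-dimethyl-2-[(E)-3-methyl-6-(2-methyl-1,3-dioxolan-2-yl)hex-3-en-1-yl]cyclohex-2-ene-1-carboxylate F4. With Pd(OAc)2 and n-Bu3P in THF at reflux, zerovalent palladium should ionize F4 anti to the formate, the formate should give a palladium hydride with loss of CO2, and the hydride should pass to the more substituted terminus C5 from the metal face, which is the same face as in step 7, so that the sequence comes back to the route at 13.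

**Further compounds**

F1 | step 10 | allyl (2E,6E)-9-[(1R,6R)-6-(acetoxymethyl)-2,6-dimethylcyclohex-2-en-1-yl]-3,7-dimethylnona-2,6-dienoate | CC(=O)OC[C@]1(C)CCC=C(C)[C@H]1CC/C(C)=C/CC/C(C)=C/C(=O)OCC=C
F2 | step 5 | methyl (2Z,6E)-2,6-dimethyl-9-(2-methyl-1,3-dioxolan-2-yl)-3-[[(1R)-1-phenylethyl]amino]nona-2,6-dienoate | COC(=O)\C(C)=C(/N[C@H](C)c1ccccc1)CC/C(C)=C/CCC1(C)OCCO1
F3 | step 5 | methyl (2R,6E)-2,6-dimethyl-9-(2-methyl-1,3-dioxolan-2-yl)-2-(3-oxopentyl)-3-[[(1R)-1-phenylethyl]imino]non-6-enoate | COC(=O)[C@](C)(CCC(=O)CC)C(=N[C@H](C)c1ccccc1)CC/C(C)=C/CCC1(C)OCCO1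
F4 | step 7 | methyl (1R,4R)-4-(formyloxy)-1,3-dimethyl-2-[(E)-3-methyl-6-(2-methyl-1,3-dioxolan-2-yl)hex-3-en-1-yl]cyclohex-2-ene-1-carboxylate | COC(=O)[C@]1(C)CC[C@@H](OC=O)C(C)=C1CC/C(C)=C/CCC2(C)OCCO2
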